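(All runs were generated by integration from invented constants; the scatter is artificial.)

If one J takes one G to make one Z, a flask can turn over no more of its J than its G covers. I tested that idea on the two earlier runs.

| flask | J | G | remark | time |
|---|---|---|---|---|
| elm | 13 mM | 11 mM (fed, over 8.0 min) | run made earlier |  |
| maple | 13 mM | 17 mM (fed, over 8.0 min) | run made earlier |  |
| flask | 13 mM | 7.80 mM (fed, over 8.0 min) |  | 3.0 d |

1. why nothing more happens at 3.0 d, or that something still does (all of J has reacted / it is still moving / G has run out first)
2. how much of the J has reacted by 3.0 d
3. how much Z there is at 3.0 d, in percent of the J charged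

- steps that have been proposed: J + G -> Z
- the reaction counts as stopped when no species that holds the J changes by six tenths of a point or more over the second half of the time

- elm (time / d: J / %, Z / %): 0.333: 15.7, 84.6; 0.833: 15.2, 83.7; 1.67: 15.4, 84.6; 2.50: 15.6, 84.4
- maple (time / d: J / %, Z / %): 0.625: 0.2, 100.2; 1.25: 0, 100.3; 1.67: 0, 99.6; 2.50: 0, 100.1

(readings scatter by 0.3 percentage points)

Across the last elm row, J and Z add up to 100 %, so the readings show no J going anywhere but into Z. The elm Z readings show no drift: Z reads 84.6 % at the first reading and 84.4 % at the last, with a scatter of 0.3 percentage points on each reading. The charges in elm give c_G/c_J = 84.6 %, which is where the Z readings lie. In maple the same ratio is 131 %, but Z reads 100.1 % and J 0 %, so the ratio has to be capped at a whole.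

That gave me my rule: the ceiling, the smaller of c_G/c_J and a whole, is the share of J that can react. When it lies below a whole, G is the limiting reagent. For the flask the ceiling is 60.0 %, since G is charged in less than J. Its 3.0 d is longer than the first flat readings of either run, so I expected it to stand at that ceiling with 40.0 % of J left.

The forecast said the same, G has run out first, with 60 % reacted and 60 % of Z, holding that “G should be used up well within 3 d”.

The outcome for the flask was this: G has run out first, with 0 % of its G left, 60.0 % of J reacted and 60.0 % of Z, which is the ceiling of 60.0 %.

    J + G → Z, rate k1*[J]^1.5*[G]^0.5 (k = 11.0 M⁻¹ min⁻¹)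

The one step ran during the feed and after it: at the end of the feed, 0.00556 d, the flask held J 67.9 %, Z 32.1 % and 46.5 % of its own G. By 1.50 d G stood at 0 %, and J and Z stayed at 40.0 % and 60.0 % through 3.00 d.

In a second flask, the same but with 7.8 mM of J, the ceiling is 100 %. That neighbour reached 99.7 % at 3.00 d, with 0.27 % of J and 0.27 % of G still there.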